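**Retrosynthetic overview**

1. Last operation builds rings A and C together: a 4-prenyloxy-2-pyrone carrying a (2R,3S)-epoxy-ketone side chain is opened by alkoxide, closes by intramolecular Claisen condensation to the phloroglucinol ring A, and the new phenoxide opens the trans-epoxide at the benzylic carbon to give ring C; acidic work-up frees the 4'-OH.
2. The pyrone epoxy ketone comes from C-acylation of the lithiated 6-methyl group of 4-prenyloxy-6-methyl-2-pyrone with a (2R,3S)-glycidic morpholine amide.
3. The glycidic amide comes from catalytic asymmetric epoxidation of an (E)-cinnamoyl morpholine (both stereocentres are set here), itself from HWE olefination of THP-protected 4-hydroxybenzaldehyde.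
4. The pyrone comes from O-prenylation of triacetic acid lactone, so the 7-O-prenyl group is in place before ring A exists.
5. Ring order: ring B is bought; oxirane (step 2, temporary); ring A then ring C in the final operation.

Assumption: THP-bearing compounds are used as the roughly 1:1 mixture of epimers at the acetal carbon (left undefined in the SMILES; the centre is removed in step 5), and 1 and 2 are bought as catalogue compounds.

**Route**

Step 1
Reactants: 1 4-(oxan-2-yloxy)benzaldehyde; 2 diethyl [2-(morpholin-4-yl)-2-oxoethyl]phosphonate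
Product: 3 (2E)-1-(morpholin-4-yl)-3-[4-(oxan-2-yloxy)phenyl]prop-2-en-1-one
Conditions: NaH, THF, 0 °C → rt
Reagents that add atoms: none
Why: Horner–Wadsworth–Emmons olefination of an aryl aldehyde with an amide-stabilised phosphonate gives the (E)-enamide, and the base-stable THP acetal is untouched.

Step 2
Reactants: 3 (2E)-1-(morpholin-4-yl)-3-[4-(oxan-2-yloxy)phenyl]prop-2-en-1-one
Product: 4 morpholin-4-yl{(2R,3S)-3-[4-(oxan-2-yloxy)phenyl]oxiran-2-yl}methanone
Conditions: Sm(O-iPr)3 (10 mol %), (S)-BINOL (10 mol %), Ph3As=O (10 mol %), TBHP (decane), 4 Å MS, THF, rt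
Reagents that add atoms: tert-butyl hydroperoxide, CC(C)(C)OO
Why: Lanthanide–BINOL-catalysed nucleophilic epoxidation of an α,β-unsaturated morpholine amide (Weitz–Scheffer type, Shibasaki catalytic asymmetric epoxidation): the chiral Sm–OOtBu species adds to one enantioface of the (E)-enamide and the enolate closes the oxirane with the trans geometry kept, setting C-2 (R) and C-3 (S) in one event; the (S)-ligand is chosen by analogy with enone epoxidation and the sense is confirmed on the first batch by chiral HPLC against the racemate.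

Step 3
Reactants: 5 4-hydroxy-6-methyl-2H-pyran-2-one (triacetic acid lactone); 6 1-bromo-3-methylbut-2-ene (prenyl bromide)
Product: 7 6-methyl-4-[(3-methylbut-2-en-1-yl)oxy]-2H-pyran-2-one
Conditions: K2CO3, DMF, rt
Reagents that add atoms: none
Why: Williamson-type O-alkylation of the vinylogous acid (pKa about 5) with a reactive allylic bromide in a dipolar aprotic solvent gives mainly the 4-O-ether, and the minor C-3-prenylated isomer is removed by chromatography.

Step 4
Reactants: 7 6-methyl-4-[(3-methylbut-2-en-1-yl)oxy]-2H-pyran-2-one; 4 morpholin-4-yl{(2R,3S)-3-[4-(oxan-2-yloxy)phenyl]oxiran-2-yl}methanone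
Product: 10 4-[(3-methylbut-2-en-1-yl)oxy]-6-{2-oxo-2-[(2R,3S)-3-[4-(oxan-2-yloxy)phenyl]oxiran-2-yl]ethyl}-2H-pyran-2-one, via lithiated pyrone 8 (not isolated), via tetrahedral lithium alkoxide 9 (not isolated)
Conditions: LDA (1.15 equiv), 7 (1.2 equiv), THF, −78 °C; then 4, −78 → −40 °C; AcOH, −78 °C
Reagents that add atoms: none
Why: Vinylogous deprotonation of the 6-methyl group gives an extended enolate that reacts at the exocyclic carbon, and its Claisen-type C-acylation by the morpholine amide (Weinreb-type ketone synthesis) stops at the chelated tetrahedral adduct until the quench, so there is no over-addition and the two oxirane stereocentres are not touched.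

Step 5
Reactants: 10 4-[(3-methylbut-2-en-1-yl)oxy]-6-{2-oxo-2-[(2R,3S)-3-[4-(oxan-2-yloxy)phenyl]oxiran-2-yl]ethyl}-2H-pyran-2-one
Product: 14 (2R,3R)-3,5-dihydroxy-2-(4-hydroxyphenyl)-7-[(3-methylbut-2-en-1-yl)oxy]-2,3-dihydro-4H-chromen-4-one (7-prenyloxyaromadendrin), via ring-opened prenyl ester 11 (not isolated), via chalcone epoxide 12 (not isolated), via THP-protected dihydroflavonol 13 (not isolated)
Conditions: n-Bu2Mg (3 equiv), prenol (12 equiv) [gives Mg(OCH2CH=CMe2)2], THF, Ar, 0 → 40 °C; then HCl, MeOH (about 0.1 M free acid), 0 °C → rt, 1 h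
Reagents that add atoms: none
Why: Proposed new method: prenyl oxide (matched to the C-4 ether so that any alkoxy exchange is degenerate) adds to the lactone carbonyl of the enolised pyrone and opens it to the (2E)-3-alkoxy-5,7-dioxo ester 11, whose Mg-chelated diketonate carbon C-6 attacks the ester (6-exo-trig intramolecular Claisen, the aldol mode being blocked by the enol ether) and aromatises to the 2,6-dihydroxy-4-prenyloxyphenyl ketone 12 (ring A), and one of the two equivalent ortho-phenoxides then opens the Mg-activated trans-epoxide at the 4-alkoxybenzylic carbon in 6-endo fashion with inversion (ring C), so C-3 keeps the R configuration of the oxirane α-carbon and C-2 becomes R (2,3-trans), after which methanolic HCl drives any unclosed epoxide through the same benzylic position and cleaves the aryl THP acetal while leaving the prenyl ether; the closest known reactions are the biomimetic (chalcone-synthase-type) Claisen ring transformation of 6-(2-oxoalkyl)-4-alkoxy-2-pyrones into acylphloroglucinols with magnesium alkoxides and the cyclisation of 2'-hydroxychalcone trans-epoxides to trans-dihydroflavonols.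

**Compound list**

1 | 4-(oxan-2-yloxy)benzaldehyde | O=Cc1ccc(OC2CCCCO2)cc1 | starting material
2 | diethyl [2-(morpholin-4-yl)-2-oxoethyl]phosphonate | CCOP(=O)(CC(=O)N1CCOCC1)OCC | starting material
3 | (2E)-1-(morpholin-4-yl)-3-[4-(oxan-2-yloxy)phenyl]prop-2-en-1-one | O=C(/C=C/c1ccc(OC2CCCCO2)cc1)N1CCOCC1 | intermediate
4 | morpholin-4-yl{(2R,3S)-3-[4-(oxan-2-yloxy)phenyl]oxiran-2-yl}methanone | O=C(N1CCOCC1)[C@@H]1O[C@H]1c1ccc(OC2CCCCO2)cc1 | intermediate
5 | 4-hydroxy-6-methyl-2H-pyran-2-one (triacetic acid lactone) | CC1=CC(O)=CC(=O)O1 | starting material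
6 | 1-bromo-3-methylbut-2-ene (prenyl bromide) | CC(C)=CCBr | starting material
7 | 6-methyl-4-[(3-methylbut-2-en-1-yl)oxy]-2H-pyran-2-one | CC1=CC(OCC=C(C)C)=CC(=O)O1 | intermediate
8 | lithiated pyrone: 6-(lithiomethyl)-4-[(3-methylbut-2-en-1-yl)oxy]-2H-pyran-2-one (not isolated) | [Li]CC1=CC(OCC=C(C)C)=CC(=O)O1 | intermediate
9 | tetrahedral lithium alkoxide: adduct of 8 to the amide carbonyl of 4, oxirane (2R,3S) (not isolated) | [Li]OC(CC1=CC(OCC=C(C)C)=CC(=O)O1)(N1CCOCC1)[C@@H]1O[C@H]1c1ccc(OC2CCCCO2)cc1 | intermediate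
10 | 4-[(3-methylbut-2-en-1-yl)oxy]-6-{2-oxo-2-[(2R,3S)-3-[4-(oxan-2-yloxy)phenyl]oxiran-2-yl]ethyl}-2H-pyran-2-one | CC(C)=CCOC1=CC(=O)OC(CC(=O)[C@@H]2O[C@H]2c2ccc(OC3CCCCO3)cc2)=C1 | intermediate
11 | ring-opened prenyl ester: 3-methylbut-2-en-1-yl (2E)-3-[(3-methylbut-2-en-1-yl)oxy]-5,7-dioxo-7-{(2R,3S)-3-[4-(oxan-2-yloxy)phenyl]oxiran-2-yl}hept-2-enoate (not isolated) | CC(C)=CCOC(=O)/C=C(\CC(=O)CC(=O)[C@@H]1O[C@H]1c1ccc(OC2CCCCO2)cc1)OCC=C(C)C | intermediate
12 | chalcone epoxide: {2,6-dihydroxy-4-[(3-methylbut-2-en-1-yl)oxy]phenyl}{(2R,3S)-3-[4-(oxan-2-yloxy)phenyl]oxiran-2-yl}methanone (not isolated) | CC(C)=CCOc1cc(O)c(C(=O)[C@@H]2O[C@H]2c2ccc(OC3CCCCO3)cc2)c(O)c1 | intermediate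
13 | THP-protected dihydroflavonol: (2R,3R)-3,5-dihydroxy-7-[(3-methylbut-2-en-1-yl)oxy]-2-[4-(oxan-2-yloxy)phenyl]-2,3-dihydro-4H-chromen-4-one (not isolated) | CC(C)=CCOc1cc(O)c2c(c1)O[C@H](c1ccc(OC3CCCCO3)cc1)[C@@H](O)C2=O | intermediate
14 | 7-prenyloxyaromadendrin: (2R,3R)-3,5-dihydroxy-2-(4-hydroxyphenyl)-7-[(3-methylbut-2-en-1-yl)oxy]-2,3-dihydro-4H-chromen-4-one | CC(C)=CCOc1cc(O)c2c(c1)O[C@H](c1ccc(O)cc1)[C@@H](O)C2=O | target

**Step count**

Total: 5 steps. Longest linear sequence: 4 steps (1 → 3 → 4 → 10 → 14; the pyrone branch 5 → 7 joins at step 4).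

**Three steps most likely to fail, with fallbacks**

Step 5 (two-ring cascade). The pyrone opening and Claisen closure may be slower than destruction of the electron-rich epoxy ketone. The phenoxide may close 5-exo at the α-carbon to give a benzofuranone. Prolonged base can also erode C-3. The fallback gives up the de novo ring A but keeps the stereochemical plan; it sets out from 4 and comes back at 14. Phloroglucinol is mono-O-prenylated (prenol, PPh3, DIAD, THF; statistical, chromatographed) to 5-[(3-methylbut-2-en-1-yl)oxy]benzene-1,3-diol F1. This is converted with dihydropyran and PPTS into the bis-THP ether F2. F2 is lithiated between the two acetal oxygens (n-BuLi, THF, 0 °C) and added to 4 at −78 °C to give the aryl epoxy ketone F3. PPTS in MeOH at rt then removes the three THP groups, and the freed 2'-phenol opens the epoxide at the benzylic carbon with inversion, giving 14.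

Step 4 (C-acylation of the pyrone anion). Metalation at ring C-3 may compete with the methyl group, the stabilised anion may add only sluggishly to the amide, and the epoxide may be attacked. The fallback replaces acylation by aldol addition and oxidation; it sets out from 4 (with 8 generated from 7 as before) and comes back at 10. The amide 4 is reduced with DIBAL-H (THF, −78 °C) to the epoxy aldehyde (2R,3S)-3-[4-(oxan-2-yloxy)phenyl]oxirane-2-carbaldehyde F4, a far better electrophile than the amide. Addition of 8 at −78 °C gives the carbinol F5 as an epimer mixture. Dess–Martin periodinane (NaHCO3, CH2Cl2, 0 °C) oxidises both epimers to 10.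

Step 2 (asymmetric epoxidation). The sense and level of induction for this electron-rich β-aryl enamide are taken by analogy, and the THP epimers make ee analysis awkward. The fallback replaces catalytic asymmetric epoxidation by a classical Darzens reaction and enzymatic kinetic resolution; it sets out from 1 and comes back at 10. Darzens condensation of 1 with methyl chloroacetate (NaOMe, MeOH, −10 °C → rt) gives the racemic trans-glycidic ester F6. Lipase-catalysed hydrolysis (Serratia marcescens lipase, toluene/aqueous buffer) removes the (2S,3R)-ester and leaves the methyl (2R,3S)-glycidate F7 (50 % at most). F7 then takes the place of 4 in step 4, with 2.2 equivalents of 8 because the β-keto product is deprotonated, and gives 10.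

**Further compounds**

F1 | step 5 | 5-[(3-methylbut-2-en-1-yl)oxy]benzene-1,3-diol | CC(C)=CCOc1cc(O)cc(O)c1
F2 | step 5 | 2,2'-({5-[(3-methylbut-2-en-1-yl)oxy]-1,3-phenylene}bis(oxy))bis(oxane) | CC(C)=CCOc1cc(OC2CCCCO2)cc(OC2CCCCO2)c1
F3 | step 5 | {2,6-bis(oxan-2-yloxy)-4-[(3-methylbut-2-en-1-yl)oxy]phenyl}{(2R,3S)-3-[4-(oxan-2-yloxy)phenyl]oxiran-2-yl}methanone | CC(C)=CCOc1cc(OC2CCCCO2)c(C(=O)[C@@H]2O[C@H]2c2ccc(OC3CCCCO3)cc2)c(OC2CCCCO2)c1
F4 | step 4 | (2R,3S)-3-[4-(oxan-2-yloxy)phenyl]oxirane-2-carbaldehyde | O=C[C@@H]1O[C@H]1c1ccc(OC2CCCCO2)cc1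
F5 | step 4 | 6-{2-hydroxy-2-[(2S,3S)-3-[4-(oxan-2-yloxy)phenyl]oxiran-2-yl]ethyl}-4-[(3-methylbut-2-en-1-yl)oxy]-2H-pyran-2-one (carbinol epimers; oxirane arranged in space as in 4) | CC(C)=CCOC1=CC(=O)OC(CC(O)[C@@H]2O[C@H]2c2ccc(OC3CCCCO3)cc2)=C1
F6 | step 2 | methyl (2RS,3SR)-3-[4-(oxan-2-yloxy)phenyl]oxirane-2-carboxylate (racemic trans) | COC(=O)[C@@H]1O[C@H]1c1ccc(OC2CCCCO2)cc1.COC(=O)[C@H]1O[C@@H]1c1ccc(OC2CCCCO2)cc1
F7 | step 2 | methyl (2R,3S)-3-[4-(oxan-2-yloxy)phenyl]oxirane-2-carboxylate | COC(=O)[C@@H]1O[C@H]1c1ccc(OC2CCCCO2)cc1
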